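**Plan**

1. Cuts: the four O–H bonds go back to O–Me. On each outer ring the C2–Br bond goes back to C2–NH2 (Sandmeyer) and the C3–Br and C5–Br bonds to C–H (electrophilic bromination). The two outer-ring C1–O ether bonds go back to an SNAr of a central hydroquinone on 4-fluoro-3-nitroanisole, and the central ring comes from bromanil.
2. Enabling feature: each outer ring has the ether oxygen on C1, bromine on C2, C3 and C5, oxygen on C4 and hydrogen on C6. A nitrogen on C2 therefore has C3 as its only free ortho position and C5 as its para position (both also ortho to the C4 oxygen), while C6 is meta to both donors.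
3. Forward order: no ring is built. The hexasubstituted central ring is prepared first and both outer rings are attached in one double SNAr. The nitro groups are reduced to amines, which steer four brominations and are then exchanged for bromine; the four methyl ethers are cleaved last.
4. Stereochemistry: the target SMILES has no stereocentre and no stereodescriptor, so the compound is treated as achiral (free rotation about the diaryl ether bonds) and nothing has to be set.

Key step: step 5

Both starting materials (bromanil and 4-fluoro-3-nitroanisole) are commercial.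

**Step 1**
Reactants: 1 bromanil (2,3,5,6-tetrabromo-1,4-benzoquinone)
Product: 2 2,5-dibromo-3,6-dimethoxy-1,4-benzoquinone
Conditions: NaOMe (2.0 equiv), MeOH, 0 °C to rt
Reagents that add atoms: sodium methoxide, [Na+].[O-]C
Why: Addition–elimination (vinylogous nucleophilic substitution) of methoxide on a tetrahaloquinone should stop at the 2,5-disubstituted stage, because the first methoxy group turns the carbonyl it is conjugated with into a vinylogous ester and so steers the second methoxide to the bromide on the opposite side, as is established for chloranil and bromanil.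

**Step 2**
Reactants: 2 2,5-dibromo-3,6-dimethoxy-1,4-benzoquinone
Product: 3 2,5-dibromo-3,6-dimethoxybenzene-1,4-diol
Conditions: Na2S2O4, EtOAc/H2O, rt, under argon
Reagents that add atoms: none
Why: Dithionite reduction of a quinone to its hydroquinone is fast and chemoselective and should leave the aryl bromides and methyl ethers untouched.

**Step 3**
Reactants: 3 2,5-dibromo-3,6-dimethoxybenzene-1,4-diol; 4 4-fluoro-3-nitroanisole (2.3 equiv)
Product: 5 1,4-dibromo-2,5-dimethoxy-3,6-bis(4-methoxy-2-nitrophenoxy)benzene
Conditions: Cs2CO3, degassed DMSO, 90 °C, argon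
Reagents that add atoms: none
Why: Double nucleophilic aromatic substitution (SNAr) of fluoride ortho to a nitro group by a bis-phenoxide, the reaction type by which hydroquinones (including 2,5-di-tert-butylhydroquinone) are converted to bis(nitrophenoxy)benzenes; the caesium phenoxide in DMSO should compensate for the flanking Br/OMe groups and for the para-methoxy group of the electrophile, and exclusion of air keeps the hydroquinone from reverting to 2.

**Step 4**
Reactants: 5 1,4-dibromo-2,5-dimethoxy-3,6-bis(4-methoxy-2-nitrophenoxy)benzene
Product: 6 2,2'-[(2,5-dibromo-3,6-dimethoxy-1,4-phenylene)bis(oxy)]bis(5-methoxyaniline)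
Conditions: Fe powder, NH4Cl, EtOH/H2O, 80 °C
Reagents that add atoms: none
Why: Béchamp-type reduction with iron under near-neutral conditions reduces aromatic nitro groups chemoselectively and should not hydrogenolyse the C–Br bonds.

**Step 5**
Reactants: 6 2,2'-[(2,5-dibromo-3,6-dimethoxy-1,4-phenylene)bis(oxy)]bis(5-methoxyaniline)
Product: 7 6,6'-[(2,5-dibromo-3,6-dimethoxy-1,4-phenylene)bis(oxy)]bis(2,4-dibromo-3-methoxyaniline)
Conditions: Br2 (4.1 equiv), AcOH/CH2Cl2, 0 °C to rt
Reagents that add atoms: bromine, BrBr
Why: Electrophilic aromatic substitution through arenium ions stabilised by the amino lone pair places bromine at the free ortho and the para position of each aniline, which are outer-ring C3 and C5 of the target, forming four C–Br bonds. The closest known reaction type is the exhaustive ortho/para bromination of free anilines (aniline to 2,4,6-tribromoaniline, 3-methoxyaniline to its 2,4,6-tribromide). No ring is closed and no stereocentre is created. The step needs regioselectivity and a stop at two bromines per ring; both attacked positions are matched, being ortho or para to nitrogen and at the same time ortho to the methoxy group. The one remaining C–H of each outer ring is meta to both strong donors and ortho only to the weakly donating aryloxy oxygen, and it lies on a ring already deactivated by two bromines, so it should stay untouched with four equivalents of bromine. The central ring is fully substituted and cannot react.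

**Step 6**
Reactants: 7 6,6'-[(2,5-dibromo-3,6-dimethoxy-1,4-phenylene)bis(oxy)]bis(2,4-dibromo-3-methoxyaniline)
Product: 9 1,4-dibromo-2,5-dimethoxy-3,6-bis(2,3,5-tribromo-4-methoxyphenoxy)benzene, via bis(diazonium) dibromide 8 (not isolated)
Conditions: t-BuONO (3 equiv), CuBr2 (2.5 equiv), MeCN, 0 to 60 °C
Reagents that add atoms: CuBr2 (copper dibromide), [Cu+2].[Br-].[Br-]
Why: Sandmeyer bromodeamination under anhydrous Doyle conditions, in which the alkyl nitrite diazotises the weakly basic, doubly ortho-substituted amines and copper-mediated electron transfer gives aryl radicals that take bromine from CuBr2; every position ortho and para to nitrogen is already substituted, so ring bromination cannot compete, and the fully substituted central ring offers no C–H for radical cyclisation to a dibenzofuran.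

**Step 7**
Reactants: 9 1,4-dibromo-2,5-dimethoxy-3,6-bis(2,3,5-tribromo-4-methoxyphenoxy)benzene
Product: 10 2,5-dibromo-3,6-bis(2,3,5-tribromo-4-hydroxyphenoxy)benzene-1,4-diol (CNP0163357.0)
Conditions: BBr3 (excess), CH2Cl2, −78 °C to rt; then H2O, work-up under argon
Reagents that add atoms: none
Why: Lewis-acid-mediated cleavage of aryl methyl ethers with BBr3 (bromide attacks the methyl group of the boron-complexed ether) works well for methoxy groups flanked by two ortho substituents and should leave the diaryl ether and C–Br bonds intact.

**Compound list**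

1 | bromanil (2,3,5,6-tetrabromo-1,4-benzoquinone) | O=C1C(Br)=C(Br)C(=O)C(Br)=C1Br | starting material
2 | 2,5-dibromo-3,6-dimethoxy-1,4-benzoquinone | COC1=C(Br)C(=O)C(OC)=C(Br)C1=O | intermediate
3 | 2,5-dibromo-3,6-dimethoxybenzene-1,4-diol | COc1c(Br)c(O)c(OC)c(Br)c1O | intermediate
4 | 4-fluoro-3-nitroanisole (1-fluoro-4-methoxy-2-nitrobenzene) | COc1ccc(F)c(c1)[N+](=O)[O-] | starting material
5 | 1,4-dibromo-2,5-dimethoxy-3,6-bis(4-methoxy-2-nitrophenoxy)benzene | COc1ccc(Oc2c(OC)c(Br)c(Oc3ccc(OC)cc3[N+](=O)[O-])c(OC)c2Br)c([N+](=O)[O-])c1 | intermediate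
6 | 2,2'-[(2,5-dibromo-3,6-dimethoxy-1,4-phenylene)bis(oxy)]bis(5-methoxyaniline) | COc1ccc(Oc2c(OC)c(Br)c(Oc3ccc(OC)cc3N)c(OC)c2Br)c(N)c1 | intermediate
7 | 6,6'-[(2,5-dibromo-3,6-dimethoxy-1,4-phenylene)bis(oxy)]bis(2,4-dibromo-3-methoxyaniline) | COc1c(Br)cc(Oc2c(OC)c(Br)c(Oc3cc(Br)c(OC)c(Br)c3N)c(OC)c2Br)c(N)c1Br | intermediate
8 | 6,6'-[(2,5-dibromo-3,6-dimethoxy-1,4-phenylene)bis(oxy)]bis(2,4-dibromo-3-methoxybenzenediazonium) dibromide | COc1c(Br)cc(Oc2c(OC)c(Br)c(Oc3cc(Br)c(OC)c(Br)c3[N+]#N)c(OC)c2Br)c([N+]#N)c1Br.[Br-].[Br-] | intermediate
9 | 1,4-dibromo-2,5-dimethoxy-3,6-bis(2,3,5-tribromo-4-methoxyphenoxy)benzene | COc1c(Br)cc(Oc2c(OC)c(Br)c(Oc3cc(Br)c(OC)c(Br)c3Br)c(OC)c2Br)c(Br)c1Br | intermediate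
10 | 2,5-dibromo-3,6-bis(2,3,5-tribromo-4-hydroxyphenoxy)benzene-1,4-diol (CNP0163357.0) | Oc1c(Br)cc(Oc2c(O)c(Br)c(Oc3cc(Br)c(O)c(Br)c3Br)c(O)c2Br)c(Br)c1Br | target

**Step count and risks**

Total steps: 7. Longest linear sequence: 7 steps (from bromanil 1).

Steps most likely to fail:

Step 3. The bis-phenoxide may be oxidised back to the quinone by traces of air or by the nitroarene. The doubly flanked phenoxide may also attack the methoxy-deactivated fluoroarene so slowly that the reaction stalls after one ether bond. The fallback sets out from 3 and forms the ether bonds by ligand coupling at iodine instead of SNAr. Commercial 4-iodo-3-nitroanisole would be oxidised with mCPBA and TsOH·H2O in MeCN and the trivalent iodine species trapped with 1,3,5-trimethoxybenzene to give (4-methoxy-2-nitrophenyl)(2,4,6-trimethoxyphenyl)iodonium tosylate F1. Deprotonation of 3 with t-BuOK in THF and treatment with F1 at room temperature should transfer the nitroaryl group to both oxygens without a metal, and the route is rejoined at 5.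

Step 6. Diazotisation of the hindered, weakly basic amines may be incomplete, and hydrogen abstraction by the aryl radicals from the solvent may compete with bromine transfer, so that one of the two positions ends as C–H. The fallback sets out from 7 and separates the two events. Diazotisation with BF3·OEt2 and t-BuONO in THF at −15 °C should precipitate the bis(diazonium) bis(tetrafluoroborate) F5, which is isolated. F5 is then converted by a catalytic Sandmeyer bromination (KBr, catalytic CuBr/CuBr2, 1,10-phenanthroline, dibenzo-18-crown-6, MeCN, rt), and the route is rejoined at 9.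

Step 5. On the dimer, bromination at the crowded position between nitrogen and methoxy may lag on one ring while the other ring begins to brominate at its last C–H, or bromine may oxidise the free aminoaryl ether, giving mixtures that are hard to separate. The fallback moves the amine-directed bromination to the monomer and sets out from 3. Commercial 2-fluoro-5-methoxyaniline would be brominated with two equivalents of Br2 in AcOH to 2,4-dibromo-6-fluoro-3-methoxyaniline F2. The amine would be oxidised with CF3CO3H (H2O2, trifluoroacetic anhydride, CH2Cl2) to 1,3-dibromo-5-fluoro-2-methoxy-4-nitrobenzene F3. Double SNAr of 3 on F3 (Cs2CO3, DMSO) should give 1,4-dibromo-2,5-dimethoxy-3,6-bis(3,5-dibromo-4-methoxy-2-nitrophenoxy)benzene F4, and reduction with Fe/NH4Cl rejoins the route at 7.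

**Further compounds**

F1 | step 3 | (4-methoxy-2-nitrophenyl)(2,4,6-trimethoxyphenyl)iodonium 4-methylbenzenesulfonate | COc1ccc([I+]c2c(OC)cc(OC)cc2OC)c(c1)[N+](=O)[O-].Cc1ccc(cc1)S(=O)(=O)[O-]
F2 | step 5 | 2,4-dibromo-6-fluoro-3-methoxyaniline | COc1c(Br)cc(F)c(N)c1Br
F3 | step 5 | 1,3-dibromo-5-fluoro-2-methoxy-4-nitrobenzene | COc1c(Br)cc(F)c([N+](=O)[O-])c1Br
F4 | step 5 | 1,4-dibromo-2,5-dimethoxy-3,6-bis(3,5-dibromo-4-methoxy-2-nitrophenoxy)benzene | COc1c(Br)cc(Oc2c(OC)c(Br)c(Oc3cc(Br)c(OC)c(Br)c3[N+](=O)[O-])c(OC)c2Br)c([N+](=O)[O-])c1Br
F5 | step 6 | 6,6'-[(2,5-dibromo-3,6-dimethoxy-1,4-phenylene)bis(oxy)]bis(2,4-dibromo-3-methoxybenzenediazonium) bis(tetrafluoroborate) | COc1c(Br)cc(Oc2c(OC)c(Br)c(Oc3cc(Br)c(OC)c(Br)c3[N+]#N)c(OC)c2Br)c([N+]#N)c1Br.F[B-](F)(F)F.F[B-](F)(F)F
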